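A ratio of two times at equal product opened this flask, in which starting material and coupling partner give product under free catalyst.

| flask | starting material | coupling partner | free catalyst | time |
|---|---|---|---|---|
| west | 200 mM | 500 mM | 4.00 mM |  |
| north | 400 mM | 500 mM | 4.00 mM |  |
| north-west | 200 mM | 500 mM | 6.00 mM |  |
| south-west | 600 mM | 1500 mM | 4.00 mM | 65 min |

| west run: time / min | west run: [product] / mM | north run: time / min | north run: [product] / mM | north-west run: time / min | north-west run: [product] / mM |
|---|---|---|---|---|---|
| 9.3 | 30.2 | 9.3 | 39.9 | 9.3 | 68.0 |
| 19 | 69.0 | 19 | 72.9 | 19 | 115.5 |
| 28 | 94.9 | 28 | 106.6 | 28 | 155.9 |
| 37 | 118.5 | 37 | 133.9 | 37 | 177.3 |
| 46 | 133.1 | 46 | 162.8 | 46 | 191.4 |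
| 56 | 154.1 | 56 | 189.7 | 56 | 197.2 |
| 65 | 169.4 | 65 | 208.6 | 65 | 199.4 |

(each reading ± 2 mM)

- Overall: starting material + coupling partner -> product, with free catalyst as catalyst.
- Constant volume, constant temperature.
- What is held in complexes is read along with the free species.
- "The second partner" is coupling partner.
- An order is taken over about fifteen percent of the charge, up and down.

- order of the initial rate in [starting material], near the charge of the west run, the rate being that where two percent of its starting material are product (one fixed amount of product, the same in the runs compared)
- order of the initial rate in [free catalyst], near the charge of the west run, the rate being that where two percent of its starting material are product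
- product in the south-west run at 65 min, as a share of the starting material charged

The north-west run reached 155.9 mM of product at 28 min, and the west run reached 154.1 mM at 56 min. Their charges of starting material and coupling partner match, so equal product means equal mixture, and the time ratio 2.00 reads as the rate ratio, for a catalyst ratio of 1.50. I supposed that the rate follows the catalyst that works and that each charge loses one fixed amount; these two runs then give a loss of 2.00 mM. The working share of the west run therefore reads as 0.500: the part of the charged free catalyst that still turns over. A small change of charge falls entirely on the working part, so its relative effect is multiplied by the inverse of that share, and I read the order in free catalyst as 2.00.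

For starting material, the west and north runs stood at 94.9 mM and 106.6 mM at 28 min, a reading of order 0.168 over the doubling, and I expected a small order near that value.

The south-west run has the west catalyst charge, hence the same working share, and the same ratio of coupling partner to starting material, the limiting reagent, at 2.50. One number was not enough here. A rate in step with [coupling partner] gives the south-west run the west share at 65 min, 84.7%. But the small order places the slowing at low [starting material], a matter of millimolar rather than of share, and the last reading of the west run left 30.6 mM unturned. I took that same amount for the south-west run, which gave 94.9%.

The forecast gave 0.15, 1.9 and 90%, differing from my share. Its grounds for the last began with “Integrating the south-west run gives about 95% at 65 min.” It then shaded that figure down to its printed value.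

The simulation gave 0.21, 2.0 and 96.6%.

    free catalyst + starting material ⇌ catalyst-substrate complex, settled at all times (22.40 M⁻¹)
    catalyst-substrate complex + coupling partner → product + free catalyst (5.598 M⁻¹ min⁻¹)
    2 starting material ⇌ idle substrate dimer, settled at all times (4.250 M⁻¹)
    free catalyst + impurity → spent catalyst

The order of 2.0 in free catalyst came from the impurity, which turned free catalyst into spent catalyst at once. The working share of 0.500 carries that effect, and its inverse, 2.00, is the order. In the simulated west run without the impurity, the working share is 1, its inverse is 1, and the order in free catalyst came to 1.0.

The data are simulated with made-up constants; scatter was added.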